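I want the leftover: how much substrate still stands in gamma and in delta at the end, and whether target has overtaken it there.

| setting | east | north-west | south-west | gamma | delta |
|---|---|---|---|---|---|
| substrate | 0.050 M | 0.050 M | 0.050 M | 0.050 M | 0.050 M |
| reagent | 1 equiv | 0.92 equiv | 0.88 equiv | 0.800 equiv | 1.20 equiv |
| remark | run made earlier | run made earlier | run made earlier |  |  |
| time |  |  |  | 1.5 h | 1.5 h |

| run | time / min | target / % | substrate / % |
|---|---|---|---|
| east | 6.00 | 0.5 | 99.6 |
| east | 15.0 | 0.7 | 98.7 |
| east | 30.0 | 3.1 | 96.9 |
| east | 50.0 | 5.1 | 94.8 |
| north-west | 12.0 | 1.4 | 99.7 |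
| north-west | 25.0 | 1.4 | 98.0 |
| north-west | 30.0 | 3.1 | 97.2 |
| north-west | 50.0 | 4.8 | 94.9 |
| south-west | 12.0 | 0.6 | 99.1 |
| south-west | 25.0 | 1.8 | 97.7 |
| south-west | 30.0 | 2.3 | 97.7 |
| south-west | 50.0 | 4.5 | 95.3 |

(each reading ± 0.3 percentage points)

* which of these there is most of at the end, counted by the substrate in it, gamma (substrate / target)
* which of these there is most of at the end, counted by the substrate in it, delta (substrate / target)
* the largest of these amounts at the end, in percent of the substrate charged, gamma
* the largest of these amounts at the end, in percent of the substrate charged, delta

- on the list of suspects stand: substrate + reagent + target -> 2 target; substrate + reagent -> target; 2 reagent -> self-condensation product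

At the last readings of the earlier runs the substrate lost matches the target gained within the scatter, and the east run still holds 94.8% substrate at 50.0 min, so I freeze substrate at its charge. Target at the last reading, divided by the equivalents of reagent, gives 5.10% in the east run, 5.22% in the north-west run and 5.11% in the south-west run, so the slope follows the reagent charge. Pooling the three gives 0.0617 h⁻¹. I call this the slope per equivalent, the fraction of the substrate charge turned into target per hour for each equivalent of reagent charged. It reads 0.0607 h⁻¹ up to 30.0 min and 0.0632 h⁻¹ after it, so I draw no knee.

Gamma therefore starts at 0.0494 h⁻¹ and delta at 0.0741 h⁻¹. Drawn straight to 1.5 h, gamma keeps 92.6% substrate and delta keeps 88.9%. Target would meet substrate at the 0.5 mark after 10.1 h in gamma and 6.75 h in delta, both later than the asked time, so I commit to substrate in both. With one reagent per target, gamma's charge, where reagent is the limiting reagent, allows a level of 20.0% substrate.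

The forecast also names substrate, but lower than my lines: 91% (88% to 93.5%) in gamma and 86% (79% to 90%) in delta. Its ground: “This is mild acceleration, pointing to some target-assisted route”.

Gamma ends with 91.7% substrate and 8.30% target; delta ends with 85.9% substrate and 14.1% target.

    substrate + reagent + target → 2 target (k = 19.0 M⁻² min⁻¹)
    substrate + reagent → target (k = 0.0140 M⁻¹ min⁻¹)
    2 reagent → self-condensation product (k = 0.220 M⁻¹ min⁻¹)

The slope per equivalent 0.0617 h⁻¹ gives delta 11.1% target at 1.5 h, and the flask stands a factor 1.27 above that. Read at 2.5 h, delta stands at 23.2% against a line of 18.5%, a factor 1.26. The slope per equivalent puts the gap in substrate between gamma and delta at 1.5 h at 3.7 percentage points. The main reason for that gap is the difference in equivalents of reagent: delta holds 85.9% substrate, and without that difference it holds 91.7%, a gap of 5.8 points.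

All runs are simulated on assumed constants; the scatter is artificial.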